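(Its constants are invented; what happens was integrated by code.)

At late times, target and starting material consume each other one for one, so their difference stays while both fall.

    starting material + target → side product (k1 = 1.1 M⁻¹ s⁻¹, Ea1 = 39.0 kJ mol⁻¹)
    second substrate + coupling partner + catalyst → catalyst + second product (k2 = 5300 M⁻² s⁻¹, Ea2 = 23.0 kJ mol⁻¹)
    starting material + coupling partner + catalyst → catalyst + target (k3 = 4100 M⁻² s⁻¹, Ea3 = 13.0 kJ mol⁻¹)
    (constants at 35 °C)

| setting | spring | summer | dusk |
|---|---|---|---|
| starting material | 0.050 M | 0.050 M | 0.050 M |
| coupling partner | 0.700 equiv | 0.700 equiv | 0.700 equiv |
| second substrate | 1.00 equiv | 1.00 equiv | 1.00 equiv |
| catalyst | 1 mol% | 1 mol% | 1 mol% |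
| temperature | 35 °C | −15 °C | 10 °C |
| time | 2.5 min | 2.5 min | 2.5 min |

- which flask leads in amount of target, in percent of the starting material charged ("all alike" within 1.5 percentage points) (spring / summer / dusk / all alike)
- how much target is there at the end, in percent of the starting material charged: spring
- how much target is there at the end, in percent of the starting material charged: summer
- how much target is there at the end, in percent of the starting material charged: dusk

- in percentages every species weighs as the starting material in it: one side product counts as two
- the list of constants is for 35 °C, to be carried to other temperatures by the activation energies

The reckoning here starts from that difference. Coupling partner, the limiting reagent, is shared between two catalysed steps. In dusk, the starting rate of target formation over that of second product is 1.09. This reckoning holds that share through the coupling and treats the coupling as over before loss begins. Each unit of target made counts two against the difference between starting material and target: one leaves the first, one joins the second. By this reckoning, that difference in dusk comes to 26.9%. This gap, starting material minus target after the coupling, is untouched by the side reaction, which takes one of each. It is also the end state: starting material tends to it as target tends to nothing. The same rule gives 38.9% for spring and 12.9% for summer.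

How fast that end is approached comes from the loss rate. Each target is lost at a rate proportional to the starting material present. Let the clock be the loss constant at the flask's temperature times the starting concentration times the time: 8.25 in spring, 0.433 in summer, 2.15 in dusk. The loss slows as starting material falls towards the gap. In dusk that slowing is a factor of 2.36. Accumulated, the ratio of target to starting material shrinks by exp(clock × gap), and the target follows from that ratio and the gap. This gives 0.701% for spring, 34.8% for summer and 12.8% for dusk. The leader is summer.

The forecast gives figures of its own, from its own coupled fractions: 0.8% for spring, 34% for summer, 13% for dusk, with summer ahead. Its starting point is that the two substrates “compete for the partner”.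

The flasks end at 0.806% in spring, 33.6% in summer and 12.9% in dusk, so summer leads. In dusk, starting material minus target reads 28.5% at 1.25 min and 28.4% at 25.0 min, beside the reckoned gap of 26.9%. A neighbour flask, dusk with 4.00 equiv of second substrate, has a reckoned gap of 70.0%. With the dusk clock of 2.15, that gap gives 2.85% target, and the neighbour flask holds 2.92%.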